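# Design of a total synthesis of CNP0605450.1 (35) by a De Mayo photocycloaddition–retro-aldol route

## The problem

The target 35 is a bicyclo[3.3.1]nonane (rings C and D) fused along C7–C8 to a cyclohepta-1,3-diene (ring B) that carries a δ-lactone (ring A) and a spiro-epoxide on the one-carbon bridge. Numbering used throughout: C1 ester bridgehead, C2, C3 (C(OH)CH3), C4 (ketone), C5 methyl bridgehead, C6, C7 (ring-fusion CH), C8 (quaternary, CH3), C9 (bridge); ring B = C7, C8, C14, C13, C12, C11, C10 (bearing CH3); lactone = C11–C15–C16(=O)–O–C17(CH3)2–C12.

There are six stereocentres (C1, C3, C5, C7, C8, C9). C1 and C5 are tied together by the bicycle, so one must carry the absolute configuration and the other must be introduced cis to it. C8 and C7 sit on the bond that joins two fully substituted carbons, the most congested bond in the molecule. C3 and C9 can be set last, because the bicycle has an open exo face at C3 and the axial C8 methyl covers one face of C9.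

Several groups will not survive rough treatment:
- the tertiary lactone C17–O bond, which becomes allylic once C12=C13 exists (acid, zerovalent palladium);
- the C15 methylene between the lactone carbonyl and the diene (base moves the diene into conjugation);
- any carbanion at C12, which expels the lactone carboxylate;
- the non-enolisable β-dicarbonyl array C1/C9/C5/C4 (retro-Claisen with nucleophilic bases);
- the epoxide, the tertiary α-ketol and the diene (electrophilic oxidants).

The enabling feature is that C10 and C13 are 1,4-related carbons flanking the lactone fusion. Ring B is therefore a cyclohepta-1,4-dione in disguise: inserting the two isopropenyl carbons C8 and C14 into the C7–C13 bond of a lactone-fused cyclopentane-1,3-dione, hung through C6 from C5, closes rings C and B at once. Because that dione is unsymmetrical, which carbonyl is the enol carbon decides the constitution, and the lactone stereocentres C11/C12, erased later, decide which face of the enone reacts.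

## Retrosynthesis

**35 ⇒ 34 ⇒ 33 ⇒ 32 (ring-B diene).** The C12=C13 bond is moved back to C13=C14 (34), the C10–CH3 bond is cut to an enol triflate (33) and the C13–H bond to a second triflate (32). The obvious neighbour, a conjugated bis(enol triflate), needs an enolate carbon at C12, which would eject the lactone carboxylate, and its two triflates are sterically alike. Kinetic enolisation instead gives two triflates of very different substitution, and the diene is conjugated last without base. Both palladium steps then run before the lactone C–O bond becomes allylic.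

**32 ⇒ 31 ⇒ 28 ⇒ 27 ⇒ 26 (oxidation pattern).** The epoxide C–O bonds, the C3–O bond and the C9=CH2 bond are removed in turn, and the triflates return to ketones. These oxidations are placed where ring B is an electron-poor bis(triflate) and C4 is the only enolisable ketone. Doing them on the diene would ask a peracid to ignore a tetrasubstituted alkene. The forward steps must distinguish the C9 from the C4 carbonyl and deliver oxygen to the exo face of C3 and the ring-D face of C9.

**26 ⇒ 25 ⇒ 24 (key step).** The C7–C8 and C13–C14 bonds are cut. The seven-membered 1,4-dione 26 comes from the cyclobutane 25 by retro-aldol cleavage of C7–C13, and 25 comes from enone 24 by [2+2] addition to the isopropenyl group. The precursor is two monocyclic or bicyclic pieces joined by one CH2. The enol of the plan is carried as its O-methyl ether on C13, so that only the C13 carbon can become the cyclobutane carbon. The forward reaction must join two fully substituted carbons and choose the isopropenyl rotamer that puts the C8 methyl toward C9.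

**24 ⇒ 10 + 21 (fragment union).** The C5–C6 bond is cut: a 2-methyl-1,3-dione nucleophile (10) and an α-methylene ketone released from acetate 21. Compared with a bridgehead aldehyde and a reductive condensation, this avoids a 2-formyl-1,3-dione that would deformylate. It also lets the acetal of 21 turn into the regiodefined enol ether in the same flask. The forward reaction must place the new arm cis to the isopropenyl group.

**21 ⇒ 19 ⇒ 18 ⇒ 16 ⇒ 14 ⇒ 12 ⇒ 11 (lactone–enone fragment).** The lactone C17–O bond, the C11–C15 bond (from 17), the C12–C17 bond (from 15) and the C6–C7 bond (a one-carbon aldehyde) are cut back to the monoacetal 12 of 11. The acetal is what differentiates the two carbonyls: the carbon next to the conjugate-addition site becomes the enol ether carbon C13. Installing C6 first, on the enone, removes every regiochemical choice in later enolisations. The asymmetric conjugate addition sets C12, the one centre that steers the key step.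

**10 ⇒ 9 ⇒ 6 ⇒ 5 ⇒ 3 ⇒ 1 + 2 + 4 (ring D).** The C4–C5 bond is cut (Claisen cyclisation of 9), the isopropenyl group is traced to a ring-opened lactone (6, 5), the C1–C2 bond to a Michael addition of 3 to 4, and the C1–C9 bond to acylation of 1 by 2. Direct α-isopropenylation of a ring-D β-keto ester would have to compete with the more acidic 1,3-dione and offers no reliable absolute control. Here the methyl-bearing carbon of 1 directs the quaternary centre and is then erased when it becomes the isopropenyl carbon.

## Roads not taken

**Alternative 1: electroreductive decarboxylative radical closure of ring C.** The cut is C6–C7, with rings A, B and D already joined through C1–C8. Cathodic reduction of a redox-active ester would release a primary C6 radical that adds 6-exo to C7, the δ-carbon of an extended unsaturated lactone; reduction and protonation at C15 would give A1.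
- Merits: A1 already holds the ring-B diene, the C9 methylidene and a C3–C4 silyl enol ether, so only about three oxidations remain. In endgame length this road is clearly better than the chosen one.
- Weak points: the precursor needs the C1–C8 bond between two quaternary carbons made beforehand by intermolecular chemistry. The radical must attack a trisubstituted carbon at the end of a long acceptor. The dienolate must be protonated at C15 rather than at the position that gives the conjugated lactone.
- Comparison: the chosen plan sets against the shorter endgame that its most hindered bond (C7–C8) is formed intramolecularly from an excited state and that its fragments meet at an unhindered CH2.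

**Alternative 2: allenic Pauson–Khand reaction, then oxygen insertion.** The cut is the C11–C12 bond plus both bonds to an extra carbonyl carbon. [Rh(CO)2Cl]2 under CO would couple an alkyne with the distal bond of a 1,1-dimethylallene to give A2, closing ring B and a cyclopentenone that holds all ring-A carbons; oxygen insertion would then make the lactone.
- Merits: a catalytic step that builds ring B and the ring-A carbons together and places C12=C13 directly; seven-membered rings by the distal allenic mode are well known. In atom economy for rings A and B it is at least as good as the chosen plan.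
- Weak points: a peracid would have to insert next to the quaternary carbon of a cross-conjugated dienone without touching its alkenes. The resulting unsaturated lactone would then need deconjugation to the C15 methylene. The C10 tertiary alcohol must be dehydrated into the ring. Rings C and D with the C1–C8 quaternary pair must again exist first.
- Comparison: the chosen plan carries the lactone intact from an early fragment and never oxidises a dienone.

**Alternative 3: three-component double annulation around the bridge carbonyl.** A β-keto ester, an acrylate and a bromomethyl dienone carrying rings A and B would be joined in one pot, forming both ring-D bonds, C5–C6 and C1–C8, to give A3.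
- Merits: by far the shortest way to the skeleton; in step economy it beats the chosen plan outright.
- Weak points: the C1–C8 bond would close by conjugate addition of a fully substituted carbon to a β,β-disubstituted enone under reversible ionic conditions, the least favourable way to make that bond. Nothing fixes the absolute configuration or the orientation of the C8 methyl. A3 still needs the enone turned into the methylated diene.
- Comparison: the chosen plan sets control against brevity: enantiopure fragments, an irreversible photochemical bond formation, and facial control by the lactone.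

Key step: step 13

Remarks on the chemistry (assumptions):
- Compound 1 is taken as a purchasable single enantiomer; otherwise asymmetric hydrogenation of the corresponding butenolide would supply it.
- Three centres are carried as epimer mixtures because each is equilibrated or becomes sp2 later: the ester α-carbon of 5–9 (C3; one epimer is drawn for 10, 23 and 24), the CH2O-bearing ring carbon of 16 and 18–23 (C7), and the ring-fusion carbon C11 of 19–23.

## Route

Step 1
Reactants: 1 (R)-4-methyloxolan-2-one; 2 N-methoxy-N-methylpropanamide
Product: 3 (3S,4R)-4-methyl-3-propanoyloxolan-2-one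
Conditions: LDA (2.1 equiv), THF, −78 °C; then 2, −78 → 0 °C; aq. NH4Cl
Reagents that add atoms: none
Why: Claisen-type C-acylation of a lactone lithium enolate by a Weinreb amide (the chelated adduct prevents over-addition and the second equivalent of base covers the acidic product); C3 is epimerisable and settles trans to the C4 methyl.

Step 2
Reactants: 3 (3S,4R)-4-methyl-3-propanoyloxolan-2-one; 4 methyl methacrylate
Product: 5 methyl 2-methyl-3-[(3R,4R)-4-methyl-2-oxo-3-propanoyloxolan-3-yl]propanoate (both epimers at the ester α-carbon)
Conditions: 4 (5 equiv), DBU (0.3 equiv), MeCN, 50 °C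
Reagents that add atoms: none
Why: Michael addition of a cyclic β-keto lactone to an acrylate; the planar enolate should be attacked on the face away from the adjacent ring methyl (1,2-induction in a five-membered ring), which fixes the quaternary carbon that becomes C1 and hence the absolute configuration of ring D.

Step 3
Reactants: 5 methyl 2-methyl-3-[(3R,4R)-4-methyl-2-oxo-3-propanoyloxolan-3-yl]propanoate
Product: 6 dimethyl (2R)-2-[(2R)-1-bromopropan-2-yl]-4-methyl-2-propanoylpentanedioate
Conditions: BBr3 (1.5 equiv), CH2Cl2, 0 °C → rt; then MeOH, 0 °C
Reagents that add atoms: boron tribromide BrB(Br)Br; methanol CO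
Why: boron-trihalide opening of a γ-lactone: bromide attacks the O–CH2 carbon of the boron-activated lactone (SN2) and methanol turns the acyloxyborane directly into the methyl ester, so no free β-keto acid, which would decarboxylate, is formed.

Step 4
Reactants: 6 dimethyl (2R)-2-[(2R)-1-bromopropan-2-yl]-4-methyl-2-propanoylpentanedioate
Product: 9 dimethyl (2R)-4-methyl-2-propanoyl-2-(prop-1-en-2-yl)pentanedioate, via selenide 7 (not isolated), via selenoxide 8 (not isolated)
Conditions: PhSeSePh, NaBH4, EtOH, 0 °C; then 6, rt; then aq. H2O2, pyridine, THF, 0 °C → rt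
Reagents that add atoms: none
Why: selenide displacement of the primary bromide and selenoxide syn-elimination; the only β-hydrogen is on the methyl-bearing carbon, so only the isopropenyl group can form and the auxiliary stereocentre is erased; the medium is too weakly basic for the ketone enolate to alkylate the bromide.

Step 5
Reactants: 9 dimethyl (2R)-4-methyl-2-propanoyl-2-(prop-1-en-2-yl)pentanedioate
Product: 10 methyl (1R)-3,5-dimethyl-2,4-dioxo-1-(prop-1-en-2-yl)cyclohexane-1-carboxylate (enolised 1,3-dione; C5 epimers)
Conditions: LiHMDS (2.2 equiv), THF, −78 → 0 °C; aq. HCl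
Reagents that add atoms: none
Why: Dieckmann-type Claisen cyclisation: the kinetic enolate of the ethyl ketone attacks the remote ester (6-exo-trig) and the product is removed as its 1,3-dione enolate; a non-nucleophilic base avoids retro-Claisen cleavage at the quaternary β-keto ester, whose configuration cannot change.

Step 6
Reactants: 11 cyclopent-4-ene-1,3-dione
Product: 12 4,4-dimethoxycyclopent-2-en-1-one
Conditions: HC(OMe)3, MeOH, TsOH·H2O (cat.), rt
Reagents that add atoms: trimethyl orthoformate COC(OC)OC
Why: acid-catalysed mono-acetalisation of an enedione; after the first acetal the remaining carbonyl is a less electrophilic enone carbonyl, so the reaction should stop at the monoacetal.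

Step 7
Reactants: 12 4,4-dimethoxycyclopent-2-en-1-one
Product: 14 5-({[tert-butyl(dimethyl)silyl]oxy}methyl)-4,4-dimethoxycyclopent-2-en-1-one (racemic), via hydroxymethyl enone 13 (not isolated)
Conditions: LDA, THF, −78 °C; HCHO (gas); then TBSOTf, 2,6-lutidine, −78 → 0 °C
Reagents that add atoms: formaldehyde C=O; tert-butyldimethylsilyl triflate CC(C)(C)[Si](C)(C)OS(=O)(=O)C(F)(F)F
Why: C5 is the only enolisable position of 12, so the kinetic enolate forms there; aldol addition to formaldehyde and silylation of the alkoxide install the future C6 before any regiochemical choice exists; loss of methoxide from this enolate would give a cyclopentadienone and is not expected at −78 °C.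

Step 8
Reactants: 14 5-({[tert-butyl(dimethyl)silyl]oxy}methyl)-4,4-dimethoxycyclopent-2-en-1-one; 15 4,4,5,5-tetramethyl-2-(prop-1-en-2-yl)-1,3,2-dioxaborolane
Product: 16 (4R)-2-({[tert-butyl(dimethyl)silyl]oxy}methyl)-3,3-dimethoxy-4-(prop-1-en-2-yl)cyclopentan-1-one (C2 epimers)
Conditions: [Rh(cod)Cl]2 (2.5 mol%), (R)-BINAP (6 mol%), aq. K3PO4, dioxane, 50 °C
Reagents that add atoms: none
Why: rhodium–BINAP-catalysed asymmetric 1,4-addition of an alkenylboron reagent to a cyclopentenone (Hayashi–Miyaura reaction); the catalyst selects the enone face and sets C4 (the future C12); the ligand enantiomer is chosen by the usual model for cyclopent-2-enone and would be exchanged for (S)-BINAP if the sense proved opposite.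

Step 9
Reactants: 16 (4R)-2-({[tert-butyl(dimethyl)silyl]oxy}methyl)-3,3-dimethoxy-4-(prop-1-en-2-yl)cyclopentan-1-one; 17 tert-butyl bromoacetate
Product: 18 tert-butyl 2-[(1S,2R)-4-({[tert-butyl(dimethyl)silyl]oxy}methyl)-3,3-dimethoxy-5-oxo-2-(prop-1-en-2-yl)cyclopentyl]acetate (C4 epimers)
Conditions: LDA (1.1 equiv), THF, −78 °C; then 17, DMPU, −78 → −40 °C
Reagents that add atoms: none
Why: kinetic deprotonation occurs at the unhindered CH2 and not at the substituted carbon next to the acetal; the enolate is alkylated anti to the vicinal isopropenyl group (trans product); this centre lies next to the ketone and is equilibrated later.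

Step 10
Reactants: 18 tert-butyl 2-[(1S,2R)-4-({[tert-butyl(dimethyl)silyl]oxy}methyl)-3,3-dimethoxy-5-oxo-2-(prop-1-en-2-yl)cyclopentyl]acetate
Product: 19 (4aS,7aR)-6-({[tert-butyl(dimethyl)silyl]oxy}methyl)-7,7-dimethoxy-1,1-dimethylhexahydrocyclopenta[c]pyran-3,5-dione (trans ring fusion; C6 epimers)
Conditions: Co(salen-tBu4) [N,N′-bis(3,5-di-tert-butylsalicylidene)cyclohexane-1,2-diaminatocobalt] (5 mol%), 1-fluoro-2,4,6-trimethylpyridinium triflate, PhSiH3, PhCF3, rt
Reagents that add atoms: none
Why: Mukaiyama-type hydrogen-atom-transfer hydroacyloxylation: a cobalt hydride gives a hydrogen atom to the 1,1-disubstituted alkene, the tertiary radical is oxidised at cobalt and captured by the ester carbonyl oxygen (six-membered ring), and the tert-butyl group leaves as isobutene; the medium is neutral, so the acetal and the adjacent stereocentre survive, whereas an acid lactonisation would ionise the acetal first and risk conjugative loss of the adjacent hydrogen.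

Step 11
Reactants: 19 (4aS,7aR)-6-({[tert-butyl(dimethyl)silyl]oxy}methyl)-7,7-dimethoxy-1,1-dimethylhexahydrocyclopenta[c]pyran-3,5-dione
Product: 21 [(4aS,7aR)-7,7-dimethoxy-1,1-dimethyl-3,5-dioxooctahydrocyclopenta[c]pyran-6-yl]methyl acetate (C6 epimers), via primary alcohol 20 (not isolated)
Conditions: HF·pyridine, THF, 0 °C; then Ac2O, pyridine, DMAP (cat.), 0 °C
Reagents that add atoms: acetic anhydride CC(=O)OC(C)=O
Why: mildly acidic desilylation and acylation of the primary alcohol; the β-hydroxy ketone is acetylated without isolation and under weak base only, so neither retro-aldol loss of formaldehyde nor premature elimination should occur.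

Step 12
Reactants: 10 methyl (1R)-3,5-dimethyl-2,4-dioxo-1-(prop-1-en-2-yl)cyclohexane-1-carboxylate; 21 [(4aS,7aR)-7,7-dimethoxy-1,1-dimethyl-3,5-dioxooctahydrocyclopenta[c]pyran-6-yl]methyl acetate
Product: 24 methyl (1R,3S,5R)-3-{[(4aR,7aR)-7-methoxy-1,1-dimethyl-3,5-dioxo-1,3,4,4a,5,7a-hexahydrocyclopenta[c]pyran-6-yl]methyl}-3,5-dimethyl-2,4-dioxo-1-(prop-1-en-2-yl)cyclohexane-1-carboxylate, via methylene ketone 22 (not isolated), via Michael adduct 23 (not isolated)
Conditions: DBU (2.5 equiv), MeCN, 0 → 40 °C
Reagents that add atoms: none
Why: three base-mediated events in one flask: E1cB loss of acetate from 21 gives the α-methylene ketone 22; the DBU enolate of the 2-methyl-1,3-dione 10 adds to it (Michael addition of the kind used to make triketone annulation precursors) and creates the quaternary C5; E1cB loss of methanol from the β-keto acetal 23 gives the vinylogous ester with the methoxy group on C13; the enolate of 10 is expected to react trans to the pseudo-axial ester on C1, that is cis to the isopropenyl group, and DBU equilibrates C11 to the cis lactone fusion.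

Step 13
Reactants: 24 methyl (1R,3S,5R)-3-{[(4aR,7aR)-7-methoxy-1,1-dimethyl-3,5-dioxo-1,3,4,4a,5,7a-hexahydrocyclopenta[c]pyran-6-yl]methyl}-3,5-dimethyl-2,4-dioxo-1-(prop-1-en-2-yl)cyclohexane-1-carboxylate
Product: 26 tetracyclic tetraketone lactone (rings A–D; ketones at C4 C9 C10 C13; 7-H endo; 8-CH3 toward C9; 3-CH3 exo), via methoxycyclobutane 25 (not isolated)
Conditions: hν (λ > 330 nm, uranium-glass filter), degassed MeCN, rt; then 1 M HCl, THF, rt
Reagents that add atoms: water O
Why: Excitation of the β-methoxy enone of 24 gives its triplet, which adds to the tethered 1,1-disubstituted alkene through a 1,4-biradical: the enone α-carbon C7 bonds first to the internal alkene carbon C8 (6-exo closure of ring C) and C13–C14 then closes the cyclobutane of 25. The closest known reaction type is the intramolecular De Mayo reaction of a 1,3-dione enol derivative, in which the [2+2] adduct is opened by retro-aldol cleavage after unmasking. Acid opens the donor–acceptor cyclobutane (the methoxy group on C13 pushes, the C10 carbonyl pulls) by breaking C7–C13, so ring B arises by two-carbon expansion of the five-membered ring; water turns the oxocarbenium ion into the C13 ketone and methanol is lost. C8 is controlled by the cis-fused lactone: its gem-dimethyl carbon on C12 covers one face of the enone, the alkene must add to the other face, and with the C6 tether held by ring D that face is reached only by the isopropenyl rotamer that points its methyl toward the C9 carbonyl (methyl axial on ring C, as in the target). C7 is quaternary in 25, becomes CH on cleavage and equilibrates through the C10 enol to the B/C trans fusion with the acyl group equatorial; the C3 methyl settles exo under the same acid. The step needs three selectivities: the enol regiochemistry, secured by the O-methyl group fixed on C13 in step 12; excitation of the enone only, secured by long-wavelength light that the saturated and β,γ-unsaturated ketones barely absorb; and the cis relation of the two arms on ring D from step 12, without which the bridge cannot close. The bond between the two fully substituted carbons C7 and C8 is made from an excited state, where steric demand is small.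

Step 14
Reactants: 26 tetracyclic tetraketone lactone
Product: 27 bis(enol triflate) of 26 (10-OTf with C10=C11; 13-OTf with C13=C14)
Conditions: KHMDS (2.3 equiv), THF, −78 °C; then PhNTf2 (2.5 equiv), −78 → −20 °C
Reagents that add atoms: N-phenylbis(trifluoromethanesulfonimide) O=S(=O)(N(c1ccccc1)S(=O)(=O)C(F)(F)F)C(F)(F)F
Why: kinetic enolisation and O-triflation: the C13 ketone loses a proton from the C14 methylene and the C10 ketone from C11 (the C7–H and the C3–H of the ring-D ketone are endo hydrogens facing each other inside the bicycle); no carbanion develops at C12, where it would expel the lactone carboxylate, and the two triflates protect ring B during the oxidations that follow.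

Step 15
Reactants: 27 bis(enol triflate) of 26
Product: 28 9-methylidene bis(enol triflate)
Conditions: Zn, CH2Br2, TiCl4, THF–CH2Cl2, 0 °C → rt
Reagents that add atoms: dibromomethane BrCBr
Why: Takai–Lombardo methylenation, non-basic and selective for ketones over esters and lactones; the bridge carbonyl C9 should be the more electrophilic ketone (strained one-carbon bridge next to the ester-bearing bridgehead, open from the ring-D side), whereas C4 is an ordinary ring ketone with both α-carbons substituted.

Step 16
Reactants: 28 9-methylidene bis(enol triflate)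
Product: 31 tertiary α-hydroxy ketone (3-OH exo; 3-CH3 endo), via silyl enol ether 29 (not isolated), via silyloxy ketone 30 (not isolated)
Conditions: TMSOTf, Et3N, CH2Cl2, 0 °C → rt; then mCPBA (1.05 equiv), NaHCO3, −20 °C; then citric acid, MeOH
Reagents that add atoms: 3-chloroperbenzoic acid OOC(=O)c1cccc(Cl)c1
Why: Rubottom oxidation: soft enolisation gives the only ketone-derived silyl enol ether now possible (C3=C4), which reacts with the peracid faster than the hindered methylidene and from the exo face of the bicyclo[3.3.1]nonane (the endo face is covered by ring C), so the hydroxyl ends exo and the methyl endo as in the target.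

Step 17
Reactants: 31 tertiary α-hydroxy ketone
Product: 32 spiro-epoxide (epoxide oxygen on the ring-D side of C9)
Conditions: mCPBA (1.5 equiv), NaHCO3, CH2Cl2, 0 °C → rt
Reagents that add atoms: 3-chloroperbenzoic acid OOC(=O)c1cccc(Cl)c1
Why: hydroxyl-directed epoxidation of a 1,1-disubstituted alkene: with the C3 methyl endo, ring D should adopt a boat that brings the exo hydroxyl over C9 and delivers the peracid to the ring-D face, which is also the open face because the axial C8 methyl covers the other; the enol triflates are too electron-poor to react.

Step 18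
Reactants: 32 spiro-epoxide
Product: 33 C10 mono(enol triflate) with cis C13=C14 alkene
Conditions: Pd(OAc)2 (5 mol%), PPh3 (10 mol%), Bu3N, HCO2H, DMF, 40 °C
Reagents that add atoms: none
Why: palladium-catalysed formate reduction of an enol triflate; oxidative addition of zerovalent palladium should be much faster at the triflate on the trisubstituted C13=C14 bond than at the one on the tetrasubstituted C10=C11 bond, and the lactone C17–O bond is not yet allylic at this stage, so it cannot ionise.

Step 19
Reactants: 33 C10 mono(enol triflate)
Product: 34 10-methyl skipped diene (C10=C11 and C13=C14)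
Conditions: MeZnCl (3 equiv), Pd(dppf)Cl2 (5 mol%), THF, 50 °C
Reagents that add atoms: methylzinc chloride C[Zn]Cl
Why: Negishi coupling of the hindered enol triflate; the organozinc reagent tolerates the lactone, the hindered ketone and the epoxide, the first equivalent being consumed by the tertiary hydroxyl.

Step 20
Reactants: 34 10-methyl skipped diene
Product: 35 CNP0605450.1
Conditions: RuHCl(CO)(PPh3)3 (5 mol%), toluene, 80 °C
Reagents that add atoms: none
Why: metal-hydride isomerisation of a 1,4-diene into conjugation: hydrometalation of the cis-disubstituted C13=C14 bond and β-hydride elimination toward the doubly allylic C12–H give the C12=C13 bond; C8 is quaternary and the tetrasubstituted C10=C11 bond does not insert, so the conjugated diene of the target is the only product expected, formed without base and so without touching the acidic C15 methylene.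

## Compound list

1 | (R)-4-methyloxolan-2-one | C[C@@H]1CC(=O)OC1 | starting material
2 | N-methoxy-N-methylpropanamide | CCC(=O)N(C)OC | starting material
3 | (3S,4R)-4-methyl-3-propanoyloxolan-2-one | CCC(=O)[C@@H]1[C@@H](C)COC1=O | intermediate
4 | methyl methacrylate | C=C(C)C(=O)OC | starting material
5 | methyl 2-methyl-3-[(3R,4R)-4-methyl-2-oxo-3-propanoyloxolan-3-yl]propanoate (epimers at the ester α-carbon) | CCC(=O)[C@@]1(CC(C)C(=O)OC)[C@@H](C)COC1=O | intermediate
6 | dimethyl (2R)-2-[(2R)-1-bromopropan-2-yl]-4-methyl-2-propanoylpentanedioate (C4 epimers) | CCC(=O)[C@@](CC(C)C(=O)OC)([C@@H](C)CBr)C(=O)OC | intermediate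
7 | dimethyl (2R)-4-methyl-2-[(2R)-1-(phenylselanyl)propan-2-yl]-2-propanoylpentanedioate | CCC(=O)[C@@](CC(C)C(=O)OC)([C@@H](C)C[Se]c1ccccc1)C(=O)OC | intermediate
8 | the Se-oxide of 7 | CCC(=O)[C@@](CC(C)C(=O)OC)([C@@H](C)C[Se](=O)c1ccccc1)C(=O)OC | intermediate
9 | dimethyl (2R)-4-methyl-2-propanoyl-2-(prop-1-en-2-yl)pentanedioate (C4 epimers) | CCC(=O)[C@@](CC(C)C(=O)OC)(C(C)=C)C(=O)OC | intermediate
10 | methyl (1R)-3,5-dimethyl-2,4-dioxo-1-(prop-1-en-2-yl)cyclohexane-1-carboxylate (enolised 1,3-dione; C5 epimers, 5R drawn) | COC(=O)[C@@]1(C(C)=C)C[C@@H](C)C(=O)C(C)C1=O | intermediate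
11 | cyclopent-4-ene-1,3-dione | O=C1CC(=O)C=C1 | starting material
12 | 4,4-dimethoxycyclopent-2-en-1-one | COC1(OC)CC(=O)C=C1 | intermediate
13 | 5-(hydroxymethyl)-4,4-dimethoxycyclopent-2-en-1-one (racemic) | COC1(OC)C=CC(=O)C1CO | intermediate
14 | 5-({[tert-butyl(dimethyl)silyl]oxy}methyl)-4,4-dimethoxycyclopent-2-en-1-one (racemic) | COC1(OC)C=CC(=O)C1CO[Si](C)(C)C(C)(C)C | intermediate
15 | 4,4,5,5-tetramethyl-2-(prop-1-en-2-yl)-1,3,2-dioxaborolane | CC(=C)B1OC(C)(C)C(C)(C)O1 | starting material
16 | (4R)-2-({[tert-butyl(dimethyl)silyl]oxy}methyl)-3,3-dimethoxy-4-(prop-1-en-2-yl)cyclopentan-1-one (C2 epimers) | CC(=C)[C@H]1CC(=O)C(CO[Si](C)(C)C(C)(C)C)C1(OC)OC | intermediate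
17 | tert-butyl bromoacetate | BrCC(=O)OC(C)(C)C | starting material
18 | tert-butyl 2-[(1S,2R)-4-({[tert-butyl(dimethyl)silyl]oxy}methyl)-3,3-dimethoxy-5-oxo-2-(prop-1-en-2-yl)cyclopentyl]acetate (C4 epimers) | CC(=C)[C@H]1[C@H](CC(=O)OC(C)(C)C)C(=O)C(CO[Si](C)(C)C(C)(C)C)C1(OC)OC | intermediate
19 | (4aS,7aR)-6-({[tert-butyl(dimethyl)silyl]oxy}methyl)-7,7-dimethoxy-1,1-dimethylhexahydrocyclopenta[c]pyran-3,5-dione (trans-fused; C6 epimers) | CC1(C)OC(=O)C[C@@H]2C(=O)C(CO[Si](C)(C)C(C)(C)C)C(OC)(OC)[C@@H]12 | intermediate
20 | (4aS,7aR)-6-(hydroxymethyl)-7,7-dimethoxy-1,1-dimethylhexahydrocyclopenta[c]pyran-3,5-dione | CC1(C)OC(=O)C[C@@H]2C(=O)C(CO)C(OC)(OC)[C@@H]12 | intermediate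
21 | [(4aS,7aR)-7,7-dimethoxy-1,1-dimethyl-3,5-dioxooctahydrocyclopenta[c]pyran-6-yl]methyl acetate (C6 epimers) | CC1(C)OC(=O)C[C@@H]2C(=O)C(COC(C)=O)C(OC)(OC)[C@@H]12 | intermediate
22 | (4aS,7aR)-7,7-dimethoxy-1,1-dimethyl-6-methylidenehexahydrocyclopenta[c]pyran-3,5-dione | CC1(C)OC(=O)C[C@@H]2C(=O)C(=C)C(OC)(OC)[C@@H]12 | intermediate
23 | Michael adduct: 10 alkylated at C3 by the (7,7-dimethoxy-1,1-dimethyl-3,5-dioxooctahydrocyclopenta[c]pyran-6-yl)methyl group (arms cis; lactone fusion drawn cis) | COC(=O)[C@@]1(C(C)=C)C[C@@H](C)C(=O)[C@](C)(CC2C(=O)[C@@H]3CC(=O)OC(C)(C)[C@@H]3C2(OC)OC)C1=O | intermediate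
24 | key-step precursor: methyl (1R,3S,5R)-3-{[(4aR,7aR)-7-methoxy-1,1-dimethyl-3,5-dioxo-1,3,4,4a,5,7a-hexahydrocyclopenta[c]pyran-6-yl]methyl}-3,5-dimethyl-2,4-dioxo-1-(prop-1-en-2-yl)cyclohexane-1-carboxylate | COC(=O)[C@@]1(C(C)=C)C[C@@H](C)C(=O)[C@](C)(CC2=C(OC)[C@@H]3[C@H](C2=O)CC(=O)OC3(C)C)C1=O | intermediate
25 | methoxycyclobutane photoadduct (C7–C8 and C13–C14 bonds formed; 13-OCH3; cyclobutane anti to the lactone) | COC(=O)[C@]12C[C@@H](C)C(=O)[C@](C)(C[C@]34C(=O)[C@@H]5CC(=O)OC(C)(C)[C@@H]5[C@@]3(OC)C[C@@]41C)C2=O | intermediate
26 | tetracyclic tetraketone lactone (rings A–D; ketones at C4, C9, C10, C13; 7-H endo; 8-CH3 toward C9; 3-CH3 exo; cis lactone fusion) | COC(=O)[C@]12C[C@@H](C)C(=O)[C@](C)(C[C@H]3C(=O)[C@@H]4CC(=O)OC(C)(C)[C@@H]4C(=O)C[C@@]31C)C2=O | intermediate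
27 | bis(enol triflate) of 26 (10-OTf, C10=C11; 13-OTf, C13=C14) | COC(=O)[C@]12C[C@@H](C)C(=O)[C@](C)(C[C@H]3C(OS(=O)(=O)C(F)(F)F)=C4CC(=O)OC(C)(C)[C@@H]4C(OS(=O)(=O)C(F)(F)F)=C[C@@]31C)C2=O | intermediate
28 | 9-methylidene bis(enol triflate) | COC(=O)[C@]12C[C@@H](C)C(=O)[C@](C)(C[C@H]3C(OS(=O)(=O)C(F)(F)F)=C4CC(=O)OC(C)(C)[C@@H]4C(OS(=O)(=O)C(F)(F)F)=C[C@@]31C)C2=C | intermediate
29 | trimethylsilyl enol ether (C3=C4) of 28 | COC(=O)[C@]12CC(C)=C(O[Si](C)(C)C)[C@](C)(C[C@H]3C(OS(=O)(=O)C(F)(F)F)=C4CC(=O)OC(C)(C)[C@@H]4C(OS(=O)(=O)C(F)(F)F)=C[C@@]31C)C2=C | intermediate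
30 | 3-trimethylsilyloxy-4-ketone (3-OSiMe3 exo) | COC(=O)[C@]12C[C@@](C)(O[Si](C)(C)C)C(=O)[C@](C)(C[C@H]3C(OS(=O)(=O)C(F)(F)F)=C4CC(=O)OC(C)(C)[C@@H]4C(OS(=O)(=O)C(F)(F)F)=C[C@@]31C)C2=C | intermediate
31 | tertiary α-hydroxy ketone (3-OH exo, 3-CH3 endo; 9-methylidene; bis(enol triflate)) | COC(=O)[C@]12C[C@@](C)(O)C(=O)[C@](C)(C[C@H]3C(OS(=O)(=O)C(F)(F)F)=C4CC(=O)OC(C)(C)[C@@H]4C(OS(=O)(=O)C(F)(F)F)=C[C@@]31C)C2=C | intermediate
32 | spiro-epoxide (epoxide oxygen on the ring-D side of C9; bis(enol triflate)) | COC(=O)[C@]12C[C@@](C)(O)C(=O)[C@](C)(C[C@H]3C(OS(=O)(=O)C(F)(F)F)=C4CC(=O)OC(C)(C)[C@@H]4C(OS(=O)(=O)C(F)(F)F)=C[C@@]31C)[C@]21CO1 | intermediate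
33 | C10 mono(enol triflate) with cis C13=C14 alkene | COC(=O)[C@]12C[C@@](C)(O)C(=O)[C@](C)(C[C@H]3C(OS(=O)(=O)C(F)(F)F)=C4CC(=O)OC(C)(C)[C@@H]4C=C[C@@]31C)[C@]21CO1 | intermediate
34 | 10-methyl skipped diene (C10=C11 and C13=C14) | COC(=O)[C@]12C[C@@](C)(O)C(=O)[C@](C)(C[C@H]3C(C)=C4CC(=O)OC(C)(C)[C@@H]4C=C[C@@]31C)[C@]21CO1 | intermediate
35 | CNP0605450.1 | COC(=O)[C@]12C[C@@](C)(O)C(=O)[C@](C)(C[C@H]3C(C)=C4CC(=O)OC(C)(C)C4=CC[C@@]31C)[C@]21CO1 | target

## Step count and least certain steps

Total: 20 steps. Longest linear sequence: 15 steps (steps 6–11, then 12–20); the ring-D branch (steps 1–5) joins at step 12.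

**Step 13 (key step).** The 1,4-biradical, which must join two fully substituted carbons, may revert faster than it closes, leaving time for competing excitation of the β,γ-unsaturated C9 ketone. The acid opening of the methoxycyclobutane may also be slow enough for the lactone to ionise. Fallback: from 24, mild aqueous acid hydrolysis of the enol ether gives the free enolised dione F1. Irradiation of F1 is the classical De Mayo reaction, whose cyclobutanol opens spontaneously to 26 without an acid step. The price is that the enol regiochemistry then rests on the tautomer equilibrium and on the facial bias of the lactone alone.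

**Step 12.** Facial selectivity in the Michael addition that creates C5 may be poor, giving the isomer with the two arms trans, which cannot bridge in step 13. Fallback: from 19, DBU gives the silyl ether vinylogous ester F2. HF·pyridine then Ac2O gives the allylic acetate F3. Allylic alkylation of 10 with F3 under Pd2(dba)3 and a chiral bis(2-diphenylphosphinobenzamide) ligand of cyclohexane-1,2-diamine returns to 24, with the catalyst, not the substrate, choosing the enolate face.

**Step 2.** Incomplete facial selectivity in the Michael addition would be carried through as loss of enantiomeric purity, because the controlling methyl-bearing centre is erased in step 4. Fallback: from 3, kinetic alkylation of the lithium enolate (LiHMDS, −78 °C) with methyl 2-(bromomethyl)acrylate gives the methylene adduct F4. Conjugate reduction with [(Ph3P)CuH]6 returns to 5.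

**Step 15.** The titanium carbenoid may attack the ring-D ketone as well, or fail at the bridge carbonyl flanked by two quaternary carbons. Fallback: from 27, addition of Me3SiCH2Li/CeCl3 at −78 °C (a smaller, more chemoselective nucleophile) gives the β-hydroxysilane F5. Peterson elimination (KH, or HF in MeCN) returns to 28.

**Step 20.** The ruthenium hydride may stop short, or may start to move the diene toward conjugation with the lactone carbonyl. Fallback: from 34 directly to 35 by radical-chain isomerisation with catalytic thiophenol and AIBN: abstraction of the doubly allylic C12–H and return of hydrogen to C14. No new compound is involved.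

## Further compounds

F1 | step 13 | free enolised dione corresponding to 24 (13-OH in place of 13-OCH3) | COC(=O)[C@@]1(C(C)=C)C[C@@H](C)C(=O)[C@](C)(CC2=C(O)[C@@H]3[C@H](C2=O)CC(=O)OC3(C)C)C1=O
F2 | step 12 | (4aR,7aR)-6-({[tert-butyl(dimethyl)silyl]oxy}methyl)-7-methoxy-1,1-dimethyl-4,4a-dihydrocyclopenta[c]pyran-3,5(1H,7aH)-dione | CC(C)(C)[Si](C)(C)OCC1=C(OC)[C@@H]2[C@H](C1=O)CC(=O)OC2(C)C
F3 | step 12 | [(4aR,7aR)-7-methoxy-1,1-dimethyl-3,5-dioxo-1,3,4,4a,5,7a-hexahydrocyclopenta[c]pyran-6-yl]methyl acetate | CC(=O)OCC1=C(OC)[C@@H]2[C@H](C1=O)CC(=O)OC2(C)C
F4 | step 2 | methyl 2-{[(3R,4R)-4-methyl-2-oxo-3-propanoyloxolan-3-yl]methyl}prop-2-enoate | CCC(=O)[C@@]1(CC(=C)C(=O)OC)[C@@H](C)COC1=O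
F5 | step 15 | 9-hydroxy-9-[(trimethylsilyl)methyl] bis(enol triflate) derived from 27 | COC(=O)[C@]12C[C@@H](C)C(=O)[C@](C)(C[C@H]3C(OS(=O)(=O)C(F)(F)F)=C4CC(=O)OC(C)(C)[C@@H]4C(OS(=O)(=O)C(F)(F)F)=C[C@@]31C)C2(O)C[Si](C)(C)C
F0 | step 20 | none | none
A1 | alternative 1 | tetracyclic silyl enol ether with C9 methylidene and ring-B diene | COC(=O)[C@]12CC(C)=C(O[Si](C)(C)C(C)(C)C)[C@](C)(C[C@H]3C(C)=C4CC(=O)OC(C)(C)C4=CC[C@@]31C)C2=C
A2 | alternative 2 | alkylidene cyclopentenone fused to ring B | COC(=O)[C@]12C[C@@H](C)C(=O)[C@](C)(C[C@H]3[C@](C)(O)C4=CC(=O)C(C)(C)C4=CC[C@@]31C)C2=O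
A3 | alternative 3 | tetracyclic triketone with ring-B enone | COC(=O)[C@]12C[C@@H](C)C(=O)[C@](C)(C[C@H]3C(=O)C4=C(CC[C@@]31C)C(C)(C)OC(=O)C4)C2=O
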